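(Readings and results come from a simulation from invented constants.)

| setting | alder | birch | teal | amber | red |
|---|---|---|---|---|---|
| Q | 0.050 M | 0.075 M | 0.10 M | 0.10 M | 0.10 M |
| L | 50 µM | 50 µM | 50 µM | 50 µM | 50 µM |
| temperature | 10 °C | 43 °C | −5 °C | 55 °C | 25 °C |
| remark | run made earlier | run made earlier |  |  |  |
| time |  |  | 2.0 h | 2.0 h | 2.0 h |

| run | time / min | D / % |
|---|---|---|
| alder | 10.0 | 100 |
| alder | 20.0 | 97 |
| alder | 30.0 | 101 |
| alder | 40.0 | 99 |
| alder | 60.0 | 100 |
| alder | 80.0 | 96 |
| birch | 1.00 | 97 |
| birch | 2.00 | 98 |
| birch | 2.50 | 96 |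
| birch | 4.00 | 96 |
| birch | 6.00 | 94 |
| birch | 8.00 | 90 |
| birch | 15.0 | 87 |

(scatter of a reading: 1.5 percentage points)

- which flask leads in amount of D, in percent of the Q charged ("all alike" within 1.5 percentage points) (teal / amber / red / all alike)
- how much D is there at the end, in percent of the Q charged: teal
- how much D is there at the end, in percent of the Q charged: amber
- how much D is there at the end, in percent of the Q charged: red



Slowness is what I read first: how slowly does D fade once it is made? Alder reads 100% at 10.0 min and 96% at 80.0 min. Birch reads 97% at 1.00 min and 87% at 15.0 min. So in alder and birch L works fast, and D is what decays.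

I take the loss of cD as first order with constant k, and I compare the mean of the first 3 readings with the mean of the last 3. Alder gives 2.53 × 10⁻⁴ min⁻¹. This is a rough reading, because its drop of 1 percentage point is smaller than the scatter of 1.5 points. Birch gives 0.00909 min⁻¹.

The two constants stand 1.56 powers of ten apart. Divided by the step in inverse temperature, this gives 4220 K. I call it the decade temperature: the powers of ten that k gains per unit of inverse temperature, which is the Arrhenius slope. I also count n, the powers of ten of cD lost, which is kt over 2.3.

Red looks nearly like alder, yet it should not end like it. At 25 °C, B gives 0.00142 min⁻¹, so red's n is 0.0741 and I expect 84.3%. Alder's n by its last reading is 0.00879, so red's n is 8.43 times alder's, and that is why I expect red to fall while alder's drop stays within the scatter.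

Teal's n is 0.00193, so I expect 99.6% if L finishes. Alder at 10 °C shows at least 0.00500 M min⁻¹ on average, and at that rate teal's charge takes 20.0 min, which is less than teal's 2.0 h and leaves room for the cold. Amber's n is 1.46, which leaves 3.47% of the D made, provided L works at 55 °C; birch, the hotter earlier run, stands at 43 °C. I put teal first.

The forecast says teal leads, with teal 98%, amber 4% and red 87%, figures that differ from mine, on the ground that “the loss is strongly temperature-dependent”.

The flasks give teal 99.8%, amber 0.0915% and red 85.4%, and teal leads. Amber ends with 85.7% of its Q and L at 0%, so my proviso fails there.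

    Q + L → D + L, rate k1*[Q]*[L]/(1 + ([Q]/Km1)) (0.192 M, k = 2270 M⁻¹ s⁻¹, Ea = 41.0 kJ mol⁻¹)
    L → G (k = 5.50 × 10⁻⁵ s⁻¹, Ea = 288 kJ mol⁻¹)
    D → J (k = 2.19 × 10⁻⁵ s⁻¹, Ea = 94.0 kJ mol⁻¹)
    (constants at 25 °C)

Red has not come to rest: its Q stands at 0%, but its D is still decaying. Ten times the time takes red's n to 0.741, so I reckon 18.2%; red gives 20.7% at 20.0 h.

The red charge run at 40 °C has, by B, an n of 0.353, so I expect D near 44.4%. That flask gives 38.0%.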